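Conventions and one assumption: germacrane-type numbering is used for every intermediate (ring A = C1–C5; ring B = C1, C5, C6, C10; ring C = C6–C10; C11/C12 = lactone α-carbon and carbonyl; C13 = acetoxymethyl carbon; C14 = methyl on C10; C15 = methyl on C4). α is the face of ring B that carries C14 and the C6 oxygen, β the opposite face. Cyclotene (1) is assumed to react as its enol tautomer; SMILES of the racemic compounds show the enantiomer that is carried forward.

## Analysis of the target

The target is a sesquiterpenoid built on a linear 5-4-5 carbotricycle (rings A, B, C) in the cis-syn-cis arrangement, with a butenolide fused to C6–C7 (C7=C11 olefin, C13 acetoxymethyl). It has seven stereocentres: C1 and C5 (the only hydrogen-bearing cyclobutane carbons), the vicinal fully substituted C6 (lactone oxygen) and C10 (methyl), C2 (acetate), C4 (methyl carbinol) and C8 (tiglate). H1, H5, C14, the C6 oxygen, the C2 and C8 ester oxygens and the C4 hydroxyl all lie on the α face, so both five-membered rings are folded onto the β face. Sensitive groups are a secondary and an allylic primary acetate, a conjugated tigloyl ester that tolerates neither hydrogenation nor radical hydration, a free tertiary alcohol, the butenolide and the strained four-membered ring. Any intermediate with a free C6 hydroxyl next to a C7 ketone is a 1-acylcyclobutanol and can ring-expand by α-ketol rearrangement. The difficulty is concentrated in ring B: four contiguous stereocentres, two of them quaternary and adjacent, with the two outer rings syn. The strategy rests on C1 and C5: C6 and C10 can be set cis on ring C alone, C1 and C5 can then be tied through a one-atom sulfonyl bridge and strapped with the three carbons of ring A, and excision of the bridge forms C1–C5 as an olefin common to rings A and B, to which both hydrogens are added last from the α face.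

## Retrosynthetic reasoning

Target 41 is cut at the C8–O acyl bond to alcohol 38 and tiglic acid (39). The tiglate is the one group that survives neither hydrogenation, radical hydration nor enolate chemistry, so it goes on last; the forward step must acylate the secondary C8 hydroxyl beside the free tertiary C4 hydroxyl.

38 is taken back through 37 and 36 (C13 acetate, C8 silyl ether) to 35, and the C4–O bond of 35 is cut to the exocyclic C4=C15 olefin of 34. The olefin is a masked tertiary alcohol that cannot compete in the earlier acylation of the C6 hydroxyl. Oxygen delivery to a planar C4 radical from the convex α face gives the required epimer, whereas methyl addition to a C4 ketone would give the wrong one. The forward hydration must leave the butenolide olefin alone.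

Butenolide 34 is cut at C7=C11 and O6–C12 to phosphonate ester 33, and this to hydroxy ketone 28 and acid 32 (from 29 and 30). An intramolecular olefination admits only one olefin geometry and brings C11–C13 in one piece. The forward steps must acylate a very hindered tertiary cyclobutanol and close the ring before that 1-acylcyclobutanol rearranges.

28 is simplified through 27 and 26 to ketone 25 by cutting the C8–O bond. C7 can enolize only towards C8, and in the syn tricycle ring A covers the β face of ring C, so an electrophilic oxygen should enter α. Ketone 25 comes from ketal 24.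

Ring A of 24 is taken back through 23 and 22 to enone 20, ketone 18 and ketal 17: C15 is cut (C4=C15 from the C4 ketone), and the C2–O bond is cut to the C2=C3 enone. The C2 oxygen is deliberately not carried through the ring contraction. On the bridged sulfone its configuration would be set with uncertain facial preference, and an aldehyde-level C2 electrophile cannot be closed onto a sulfone carbanion because it is enolizable. On the cup-shaped tricycle the α face of ring A is the only open one, so conjugate delivery of a boron nucleophile gives the target configuration directly and no inversion is needed.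

17 is cut at the two C–H bonds on C1 and C5 to cyclobutene 16. The forward hydrogenation must add both hydrogens to the α face, which folds ring A onto the β face and creates the cis-syn-cis tricycle.

16 is cut at C1=C5 by reinserting a sulfonyl bridge, which gives the bridgehead α-chloro sulfone 14. This is the key disconnection: it removes rings A and B in one stroke, leaves only a thiolane fused to ring C plus a three-carbon strap, and needs no stereocontrol because C1 and C5 become trigonal.

14 is taken back through 13 and 12 to bridged keto sulfone 11, which is cut at C5–C4 (sulfone–ester cyclization) to 10 and at C1–C2 (conjugate addition) to sulfone 8 and methyl acrylate (9). The acrylate supplies C2–C4 with C4 at the carboxyl level, so the ring is closed onto an ester and no enolizable aldehyde or 1,3-dicarbonyl appears. The C6 hydroxyl is kept free at this stage: as the alkoxide it cannot be expelled from a neighbouring carbanion and it steers the first deprotonation to C1.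

8 comes from 7 by oxidation at sulfur, 7 from racemic 6 by ketalization with an enantiopure C2-symmetric diol (the resolution), 6 from 5, and 5 is cut at C1–C10 and C5–C6 to enol acetate 2 and the ylide precursor 3; 2 is the acetate of cyclotene (1). The cycloaddition sets the two quaternary centres C6 and C10 cis in one suprafacial step.

## Alternatives that were turned down

Alternative 1: Both cyclobutane bonds, C1–C5 and C6–C10, are cut, which leads to the ten-membered germacra-1(10),5,7(11)-trien-12,6-olide A2 with both ring olefins ring-cis. Forward, irradiation of A2 would join the two olefins across the ring to the 8-hydroxy tetracycle A1, which is identical with 38 and one acylation from the target. In its favour: it follows the likely biogenesis, forms two bonds, three rings and four stereocentres in one step, and is unbeatable in step economy once A2 is in hand. Against it: A2 is itself a hard target, a functionalized ten-membered ring with two Z-trisubstituted olefins, a γ-alkylidene butenolide and three stereocentres. The outcome of the photoreaction also depends on a single reactive conformer. A straight rather than a crossed adduct, and the syn rather than the anti tricycle, are both required, while E/Z isomerization and sigmatropic shifts of the dienolide chromophore compete. On convergence and atom economy this alternative is stronger; the chosen route offers instead stereocentres set one at a time by ground-state, face-controlled reactions, and no macrocycle.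

Alternative 2: The C8–C9 and C10–C14 bonds are cut on a ring A/ring B cyclobutanone, which leads to the α-methylene cyclobutanone A4. Forward, 2-lithio-2-methyl-1,3-dithiane would add to the exocyclic carbon and the enolate would be methylated on the convex face to give the C10-quaternary cyclobutanone A3. In its favour: ring B is made early by reliable ketene chemistry, C1, C5 and C10 are set on a rigid bicyclo[3.2.0] frame with clear convex-face control, and ring A stereocentres could come from a chiral cyclopentene, so no resolution is needed; on early stereocontrol it is stronger than the chosen route. Against it: A4 is a strained, polymerizable acceptor on which 1,2-addition and ring opening compete with the conjugate addition. A3 still lacks ring C, the C6 oxygen and the whole lactone, and ring C must then be closed onto the concave face. The closure is an aldol onto the cyclobutanone carbonyl, which creates exactly the retro-aldol-prone and ring-expansion-prone cyclobutanol discussed above, with C7 and C8 still at the wrong oxidation level. The chosen route makes C6 and C10 together with their oxygen and methyl substituents before the four-membered ring exists.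

Alternative 3: Only C6–C10 is cut, which leads to the ring-A-fused 2-benzyloxy-5-methyltropone A6. Forward, irradiation would close C6–C10 by disrotatory 4π electrocyclization to the bicyclo[3.2.0]heptadienone A5, which carries the same C1=C5 cyclobutene as 16 and would share the α-face hydrogenation. In its favour: tropolone ether photochemistry is well known, both quaternary centres and the C7 ketone with a C8=C9 enone arise in one step, and the route to the tricycle is shorter than the chosen one. Against it: a regiodefined, ring-fused tropolone must be built first. The primary photoproduct of tropolone ethers is prone to a second photorearrangement (1,3-acyl shift). The only stereocentre present (C2) is remote from C6 and C10, so a mixture of diastereomers is expected. The cyclobutene is also conjugated to a C4 ketone. The chosen contraction is thermal, regiochemically unambiguous, and starts from material resolved at an early, simple stage.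

Key step: step 11

## Steps

Step 1
Reactants: 1 3-methylcyclopentane-1,2-dione (cyclotene)
Product: 2 2-acetoxy-3-methylcyclopent-2-en-1-one
Conditions: Ac2O, Et3N, DMAP (cat.), CH2Cl2, 0 °C to rt
Reagents that add atoms: acetic anhydride, CC(=O)OC(C)=O
Why: O-Acylation of the diosphenol enol; it removes the acidic OH that would quench the ylide of step 2 and makes the tetrasubstituted olefin more electron-poor.

Step 2
Reactants: 2 2-acetoxy-3-methylcyclopent-2-en-1-one; 3 chloromethyl (trimethylsilyl)methyl sulfide
Product: 5 rac-cis-3a-acetoxy-6a-methylhexahydro-1H-cyclopenta[c]thiophen-4-one, via thiocarbonyl ylide 4 (not isolated)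
Conditions: CsF, MeCN, rt, slow addition of 3 (3 equiv)
Reagents that add atoms: none
Why: Fluoride-induced 1,3-elimination gives the parent thiocarbonyl ylide, which should add to the enone olefin in a [3+2] cycloaddition; the suprafacial addition forms C1–C10 and C5–C6 and fixes the C6 oxygen and C14 cis; the product is racemic.

Step 3
Reactants: 5 rac-cis-3a-acetoxy-6a-methylhexahydro-1H-cyclopenta[c]thiophen-4-one
Product: 6 rac-cis-3a-hydroxy-6a-methylhexahydro-1H-cyclopenta[c]thiophen-4-one
Conditions: K2CO3 (0.2 equiv), MeOH, 0 °C
Reagents that add atoms: none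
Why: Methanolysis of the tertiary α-keto acetate, assisted by the neighbouring ketone; the free C6 hydroxyl is needed as an alkoxide in steps 6 and 7.

Step 4
Reactants: 6 rac-cis-3a-hydroxy-6a-methylhexahydro-1H-cyclopenta[c]thiophen-4-one
Product: 7 (3aR,6aS)-3a-hydroxy-6a-methylhexahydro-1H-cyclopenta[c]thiophen-4-one (2R,3R)-butane-2,3-diyl ketal
Conditions: (2R,3R)-2,3-bis(trimethylsilyloxy)butane, Me3SiOTf (cat.), CH2Cl2, −78 to −20 °C; K2CO3/MeOH work-up; chromatographic separation of the two diastereomers
Reagents that add atoms: (2R,3R)-2,3-bis(trimethylsilyloxy)butane, C[C@@H](O[Si](C)(C)C)[C@@H](C)O[Si](C)(C)C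
Why: Noyori ketalization of the hindered C7 ketone; the C2-symmetric diol creates no stereocentre at C7 but turns the two enantiomers into separable diastereomers (the resolution) and masks the ketone for the carbanion chemistry.

Step 5
Reactants: 7 (3aR,6aS)-hydroxy ketal sulfide
Product: 8 (3aR,6aS)-3a-hydroxy-6a-methylhexahydro-1H-cyclopenta[c]thiophen-4-one 2,2-dioxide (2R,3R)-butane-2,3-diyl ketal
Conditions: mCPBA (2.2 equiv), NaHCO3, CH2Cl2, 0 °C to rt
Reagents that add atoms: 3-chloroperbenzoic acid, OOC(=O)c1cccc(Cl)c1
Why: Standard sulfide-to-sulfone oxidation; the buffer protects the ketal.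

Step 6
Reactants: 8 hydroxy ketal sulfone; 9 methyl acrylate
Product: 10 sulfone 8 carrying a 2-(methoxycarbonyl)ethyl group on C1 (the S–CH2 next to C10) cis to the C6 hydroxyl and C14
Conditions: n-BuLi (2.05 equiv), THF, −78 to −40 °C; 9 (1.0 equiv), −78 °C; AcOH quench
Reagents that add atoms: none
Why: The first equivalent gives the C6 lithium alkoxide, which cannot be expelled by E1cB; the second should remove a C1 proton, since C1 is the less hindered α-carbon and its lithium sits in a five-membered chelate with the alkoxide, whereas a C5 carbanion would be adjacent to the negative oxygen. Michael addition of the α-sulfonyl carbanion to the acrylate forms C1–C2 on the chelated α face.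

Step 7
Reactants: 10 C1-(2-methoxycarbonylethyl) sulfone
Product: 11 bridged keto sulfone (8-thiabicyclo[3.2.1]octan-2-one 8,8-dioxide whose two-carbon bridge C10–C6 is shared with ring C; C4 ketone; bridge C2–C3–C4 on the α face; C6–OH free)
Conditions: LiN(i-Pr)2 (3.2 equiv), THF, −78 to −20 °C; AcOH quench
Reagents that add atoms: none
Why: Dieckmann-type sulfone–ester cyclization: the C5 carbanion acylates the ester (6-exo-trig) and the strap can only close cis across the α face; with C6 as alkoxide and C2 a methylene there is no β-leaving group anywhere, and enolization of the product at C3 drives the closure.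

Step 8
Reactants: 11 bridged keto sulfone
Product: 12 C4 dimethyl ketal of 11
Conditions: MeOSiMe3 (3 equiv), Me3SiOTf (cat.), CH2Cl2, −78 to −30 °C; K2CO3/MeOH work-up
Reagents that add atoms: methoxytrimethylsilane, CO[Si](C)(C)C
Why: Noyori ketalization of the electron-poor α-sulfonyl ketone; it removes the only enolizable position before bridgehead metalation and gives a ketal that is more labile than the one at C7 for later differentiation.

Step 9
Reactants: 12 hydroxy bis-ketal sulfone
Product: 13 C6 methoxymethyl ether of 12
Conditions: MOMCl, i-Pr2NEt, Bu4NI (cat.), ClCH2CH2Cl, 60 °C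
Reagents that add atoms: chloromethyl methyl ether, COCCl
Why: Alkylation of the tertiary alcohol with a small, very reactive α-chloro ether; in the bridged skeleton an ether at C6 can no longer be lost by β-elimination, and capping prevents retro-aldol opening of a β-oxido sulfone under the basic key step.

Step 10
Reactants: 13 bridged sulfone
Product: 14 bridgehead α-chloro sulfone (chlorine on C1, the bridgehead next to C10)
Conditions: LiN(i-Pr)2 (1.2 equiv), THF, −78 °C; C2Cl6, −78 to 0 °C
Reagents that add atoms: hexachloroethane, ClC(Cl)(Cl)C(Cl)(Cl)Cl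
Why: α-Sulfonyl carbanions need no planarity and form at bridgeheads; C1–H is the more accessible bridgehead (C5 is flanked by the ketal and the ether-bearing C6) and chlorine is transferred with retention; a C5 chloride would contract to the same olefin.

Step 11
Reactants: 14 bridgehead α-chloro sulfone
Product: 16 tricyclic C1=C5 olefin (bicyclo[3.2.0]hept-1(5)-ene fused at C6–C10 to ring C), via episulfone 15 (not isolated)
Conditions: KOt-Bu (3 equiv), THF, −78 to 0 °C
Reagents that add atoms: none
Why: tert-Butoxide removes the C5 bridgehead proton, and the carbanion displaces chloride from C1 in a 1,3-elimination through the W-shaped H–C5–S–C1–Cl array to give episulfone 15, which loses SO2 cheletropically to the C1=C5 olefin. This is the Ramberg–Bäcklund reaction in the form known for bridgehead α-halo sulfones of thiabicycloalkanes, which give ring-fusion olefins. Ring B arises by contraction of the thiolane (3-exo-tet closure of the thiirane, then extrusion), and ring A in the same event by contraction of the six-membered thiane that contained the three-carbon strap. No stereocentre is created: C1 and C5 become trigonal and C6 and C10 are untouched. The selectivity needed is the 1,3-elimination over β-elimination, and the bridged skeleton secures it, because loss of HCl across C1–C2, of methoxide from C4 or of the ether oxygen from C6 would each put a double bond at a bridgehead. The capped C6 oxygen rules out retro-aldol opening and the C4 ketal removes the only enolizable ketone. The strained olefin should be hydrogenated without delay.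

Step 12
Reactants: 16 tricyclic C1=C5 olefin
Product: 17 cis-syn-cis tricycle (H1 and H5 α; C4 dimethyl ketal; C6 OMOM; C7 butanediol ketal)
Conditions: H2 (1 atm), Pd/C, EtOAc, rt
Reagents that add atoms: none
Why: The strained tetrasubstituted olefin should hydrogenate readily by syn addition from the α face: the β face is screened by ring C (endo C9–H and the inward ketal oxygen on C7), the α face carries only the angular methyl and the MOM ether; this sets C1 and C5 and folds ring A onto the β face.

Step 13
Reactants: 17 cis-syn-cis bis-ketal
Product: 18 C4 ketone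
Conditions: PPTS, THF/H2O, rt
Reagents that add atoms: water, O
Why: An acyclic dimethyl ketal hydrolyses far faster than the substituted dioxolane at the hindered C7 or the MOM ether.

Step 14
Reactants: 18 C4 ketone
Product: 20 C2=C3 enone (cyclopent-2-enone in ring A), via trimethylsilyl enol ether 19 (not isolated)
Conditions: LiN(SiMe3)2, Me3SiCl, THF, −78 °C; then Pd(OAc)2 (1.1 equiv), MeCN, rt
Reagents that add atoms: none
Why: Saegusa–Ito dehydrogenation; enolization can only go towards C3 because C5 is a cyclobutane ring-fusion carbon.

Step 15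
Reactants: 20 C2=C3 enone
Product: 22 C2α-hydroxy C4 ketone, via C2 pinacol boronate 21 (not isolated)
Conditions: CuCl (5 mol%), NaOt-Bu (10 mol%), Xantphos (5 mol%), B2pin2, MeOH, THF, rt; then NaBO3·4H2O, THF/H2O, rt
Reagents that add atoms: sodium perborate, [Na+].[O-]OB=O
Why: Copper-catalysed conjugate borylation; the boryl copper species should add to C2 from the convex α face of ring A (the β face is the cavity under ring C), and oxidation with retention gives the C2 hydroxyl cis to H1, the configuration of the target.

Step 16
Reactants: 22 C2α-hydroxy C4 ketone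
Product: 23 C2α-hydroxy C4=C15 exocyclic olefin
Conditions: Zn, CH2Br2, TiCl4 (pre-formed Lombardo reagent), THF/CH2Cl2, 0 °C to rt
Reagents that add atoms: dibromomethane, BrCBr
Why: Takai–Lombardo methylenation is non-basic, so the β-hydroxy ketone should neither eliminate nor undergo retro-aldol cleavage.

Step 17
Reactants: 23 homoallylic alcohol
Product: 24 C2α-acetate
Conditions: Ac2O, pyridine, DMAP (cat.), CH2Cl2, 0 °C
Reagents that add atoms: acetic anhydride, CC(=O)OC(C)=O
Why: Acetylation of the only free hydroxyl installs the C2 acetate of the target.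

Step 18
Reactants: 24 C2 acetate with C7 ketal
Product: 25 C7 ketone (C6 OMOM)
Conditions: TsOH·H2O (0.2 equiv), THF/H2O (4:1), 40 °C
Reagents that add atoms: water, O
Why: Acid hydrolysis of the dioxolane; the MOM ether stays on, so no 1-acylcyclobutanol is exposed to acid, and conditions are kept mild for the exocyclic olefin.

Step 19
Reactants: 25 C7 ketone
Product: 26 C8α-hydroxy C7 ketone
Conditions: KN(SiMe3)2 (1.1 equiv), THF, −78 °C; 2-(phenylsulfonyl)-3-phenyloxaziridine; AcOH quench
Reagents that add atoms: 2-(phenylsulfonyl)-3-phenyloxaziridine, O=S(=O)(c1ccccc1)N1OC1c1ccccc1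
Why: Davis hydroxylation of the only possible enolate (C7=C8); oxygen should be transferred to the α face of ring C because ring A covers the β face in the syn tricycle, giving C8–OH cis to C14.

Step 20
Reactants: 26 C8α-hydroxy ketone
Product: 27 C8 tert-butyldimethylsilyl ether
Conditions: TBSOTf, 2,6-lutidine, CH2Cl2, −78 °C
Reagents that add atoms: tert-butyldimethylsilyl triflate, CC(C)(C)[Si](C)(C)OS(=O)(=O)C(F)(F)F
Why: Silylation keeps the C8 hydroxyl out of the C6 acylation and is removable with fluoride at the end.

Step 21
Reactants: 27 C6 OMOM ketone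
Product: 28 C6 hydroxy C7 ketone (1-acylcyclobutanol)
Conditions: Me3SiOTf, 2,2′-bipyridyl, CH2Cl2, 0 °C; then H2O
Reagents that add atoms: none
Why: MOM ethers are cleaved under these nearly neutral conditions through a pyridinium-type methyl ether that hydrolyses on adding water; silyl ether, acetate and olefin should be untouched and the α-ketol is never exposed to strong acid or base.

Step 22
Reactants: 29 ethyl 2-(diethoxyphosphoryl)acrylate; 30 4-methoxybenzyl alcohol
Product: 31 ethyl 2-(diethoxyphosphoryl)-3-[(4-methoxybenzyl)oxy]propanoate (racemic)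
Conditions: KOt-Bu (5 mol%), THF, 0 °C
Reagents that add atoms: none
Why: Oxa-Michael addition of the alkoxide to the doubly activated olefin.

Step 23
Reactants: 31 phosphono ester
Product: 32 2-(diethoxyphosphoryl)-3-[(4-methoxybenzyl)oxy]propanoic acid (racemic)
Conditions: LiOH·H2O (1.1 equiv), THF/H2O, 0 °C; then 1 M HCl
Reagents that add atoms: lithium hydroxide, [Li+].[OH-]
Why: Saponification of the carboxylic ester only (phosphonate esters are inert); kept cold to suppress retro-Michael loss of the alkoxide.

Step 24
Reactants: 28 C6 hydroxy C7 ketone; 32 phosphono acid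
Product: 33 C6 ester of 28 with 32 (epimers at the phosphonate carbon)
Conditions: DCC, DMAP, CH2Cl2, 0 °C to rt
Reagents that add atoms: none
Why: Steglich esterification; α-phosphono acids are activated through a phosphonoketene, a small electrophile that should reach the hindered tertiary alcohol under nearly neutral conditions.

Step 25
Reactants: 33 phosphonate ester
Product: 34 butenolide (C7=C11; C13 OPMB; C8 OTBS; C2 OAc; C4=C15)
Conditions: K2CO3, 18-crown-6, toluene, rt
Reagents that add atoms: none
Why: Intramolecular Horner–Wadsworth–Emmons olefination closes the five-membered lactone with the only possible geometry; loss of the β-alkoxide from the carbanion is reversible whereas olefination is not, and the mild base should spare C8.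

Step 26
Reactants: 34 butenolide with C4=C15
Product: 35 C4α tertiary alcohol (C15 methyl β)
Conditions: Co(acac)2 (20 mol%), PhSiH3, O2 (1 atm), i-PrOH, rt; then aq. Na2S2O3
Reagents that add atoms: dioxygen, O=O
Why: Mukaiyama hydration; hydrogen-atom transfer should occur at the electron-rich 1,1-disubstituted olefin and not at the tetrasubstituted, electron-poor butenolide olefin, and the planar C4 radical is trapped by O2 from the convex α face, giving the hydroxyl cis to H5.

Step 27
Reactants: 35 C13 PMB ether
Product: 36 C13 primary alcohol
Conditions: DDQ, CH2Cl2/pH 7 buffer, 0 °C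
Reagents that add atoms: none
Why: Oxidative cleavage of the 4-methoxybenzyl ether; esters, silyl ether and tertiary alcohol are inert.

Step 28
Reactants: 36 C13 alcohol
Product: 37 C13 acetate
Conditions: Ac2O, pyridine, CH2Cl2, 0 °C
Reagents that add atoms: acetic anhydride, CC(=O)OC(C)=O
Why: The primary allylic alcohol is acetylated; the tertiary C4 hydroxyl does not react under these conditions.

Step 29
Reactants: 37 C8 silyl ether
Product: 38 C8α alcohol (the target lacking the tigloyl group)
Conditions: HF·pyridine, pyridine, THF, 0 °C to rt
Reagents that add atoms: none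
Why: Fluoride desilylation under buffered conditions that leave both acetates and the lactone intact.

Step 30
Reactants: 38 C8α alcohol; 39 tiglic acid
Product: 41 CNP0210373.1, via mixed tigloyl trichlorobenzoyl anhydride 40 (not isolated)
Conditions: 39, 2,4,6-trichlorobenzoyl chloride, Et3N, toluene, rt; then 38, DMAP, rt
Reagents that add atoms: none
Why: Yamaguchi esterification; the secondary C8 hydroxyl is acylated with retention, the tertiary C4 hydroxyl is not, and the E geometry of the tiglate is the stable one.

## Compound list

1 | 3-methylcyclopentane-1,2-dione (cyclotene) | CC1CCC(=O)C1=O | starting material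
2 | 2-acetoxy-3-methylcyclopent-2-en-1-one | CC1=C(OC(C)=O)C(=O)CC1 | intermediate
3 | chloromethyl (trimethylsilyl)methyl sulfide | C[Si](C)(C)CSCCl | starting material
4 | thioformaldehyde S-methylide (thiocarbonyl ylide) | C=[S+][CH2-] | intermediate
5 | rac-cis-3a-acetoxy-6a-methylhexahydro-1H-cyclopenta[c]thiophen-4-one (racemate) | C1C[C@]2(C)CSC[C@]2(OC(C)=O)C1=O | intermediate
6 | rac-cis-3a-hydroxy-6a-methylhexahydro-1H-cyclopenta[c]thiophen-4-one (racemate) | C1C[C@]2(C)CSC[C@]2(O)C1=O | intermediate
7 | (3aR,6aS)-3a-hydroxy-6a-methylhexahydro-1H-cyclopenta[c]thiophen-4-one (2R,3R)-butane-2,3-diyl ketal | C1C[C@]2(C)CSC[C@]2(O)C13O[C@H](C)[C@@H](C)O3 | intermediate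
8 | sulfone (2,2-dioxide) of 7 | C1C[C@]2(C)CS(=O)(=O)C[C@]2(O)C13O[C@H](C)[C@@H](C)O3 | intermediate
9 | methyl acrylate | C=CC(=O)OC | starting material
10 | sulfone 8 with a 2-(methoxycarbonyl)ethyl group on C1, cis to C6–OH and C14 | C1C[C@]2(C)[C@@H](CCC(=O)OC)S(=O)(=O)C[C@]2(O)C13O[C@H](C)[C@@H](C)O3 | intermediate
11 | bridged keto sulfone: C4 ketone, C2–C3–C4 strap on the α face, sulfonyl bridge on the ring C side, C6–OH, C7 butanediol ketal | C1C[C@]2(C)[C@H]3CCC(=O)[C@H](S3(=O)=O)[C@]2(O)C14O[C@H](C)[C@@H](C)O4 | intermediate
12 | C4 dimethyl ketal of 11 | C1C[C@]2(C)[C@H]3CCC(OC)(OC)[C@H](S3(=O)=O)[C@]2(O)C14O[C@H](C)[C@@H](C)O4 | intermediate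
13 | C6 methoxymethyl ether of 12 | C1C[C@]2(C)[C@H]3CCC(OC)(OC)[C@H](S3(=O)=O)[C@]2(OCOC)C14O[C@H](C)[C@@H](C)O4 | intermediate
14 | bridgehead α-chloro sulfone (Cl on C1) | C1C[C@]2(C)[C@@]3(Cl)CCC(OC)(OC)[C@H](S3(=O)=O)[C@]2(OCOC)C14O[C@H](C)[C@@H](C)O4 | intermediate
15 | episulfone (thiirane 1,1-dioxide across C1–C5, sulfonyl group on the β face) | C1C[C@]2(C)[C@@]34CCC(OC)(OC)[C@@]3(S4(=O)=O)[C@]2(OCOC)C15O[C@H](C)[C@@H](C)O5 | intermediate
16 | tricyclic C1=C5 olefin (bicyclo[3.2.0]hept-1(5)-ene fused to ring C; C4 dimethyl ketal, C6 OMOM, C7 butanediol ketal) | C1C[C@]2(C)C3=C([C@]2(OCOC)C14O[C@H](C)[C@@H](C)O4)C(OC)(OC)CC3 | intermediate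
17 | cis-syn-cis tricycle, H1 and H5 α | C1C[C@]2(C)[C@@H]3CCC(OC)(OC)[C@@H]3[C@]2(OCOC)C14O[C@H](C)[C@@H](C)O4 | intermediate
18 | C4 ketone of the tricycle | C1C[C@]2(C)[C@@H]3CCC(=O)[C@@H]3[C@]2(OCOC)C14O[C@H](C)[C@@H](C)O4 | intermediate
19 | C3=C4 trimethylsilyl enol ether | C1C[C@]2(C)[C@@H]3CC=C(O[Si](C)(C)C)[C@@H]3[C@]2(OCOC)C14O[C@H](C)[C@@H](C)O4 | intermediate
20 | C2=C3 enone | C1C[C@]2(C)[C@@H]3C=CC(=O)[C@@H]3[C@]2(OCOC)C14O[C@H](C)[C@@H](C)O4 | intermediate
21 | C2α pinacol boronate of the C4 ketone | C1C[C@]2(C)[C@@H]3[C@@H](B5OC(C)(C)C(C)(C)O5)CC(=O)[C@@H]3[C@]2(OCOC)C14O[C@H](C)[C@@H](C)O4 | intermediate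
22 | C2α-hydroxy C4 ketone | C1C[C@]2(C)[C@@H]3[C@@H](O)CC(=O)[C@@H]3[C@]2(OCOC)C14O[C@H](C)[C@@H](C)O4 | intermediate
23 | C2α-hydroxy C4=C15 olefin | C1C[C@]2(C)[C@@H]3[C@@H](O)CC(=C)[C@@H]3[C@]2(OCOC)C14O[C@H](C)[C@@H](C)O4 | intermediate
24 | C2α-acetate, C4=C15, C7 ketal | C1C[C@]2(C)[C@@H]3[C@@H](OC(C)=O)CC(=C)[C@@H]3[C@]2(OCOC)C14O[C@H](C)[C@@H](C)O4 | intermediate
25 | C7 ketone (C6 OMOM) | C1C[C@]2(C)[C@@H]3[C@@H](OC(C)=O)CC(=C)[C@@H]3[C@]2(OCOC)C1=O | intermediate
26 | C8α-hydroxy C7 ketone | O[C@H]1C[C@]2(C)[C@@H]3[C@@H](OC(C)=O)CC(=C)[C@@H]3[C@]2(OCOC)C1=O | intermediate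
27 | C8α tert-butyldimethylsilyl ether | CC(C)(C)[Si](C)(C)O[C@H]1C[C@]2(C)[C@@H]3[C@@H](OC(C)=O)CC(=C)[C@@H]3[C@]2(OCOC)C1=O | intermediate
28 | C6 hydroxy C7 ketone (MOM removed) | CC(C)(C)[Si](C)(C)O[C@H]1C[C@]2(C)[C@@H]3[C@@H](OC(C)=O)CC(=C)[C@@H]3[C@]2(O)C1=O | intermediate
29 | ethyl 2-(diethoxyphosphoryl)acrylate | C=C(C(=O)OCC)P(=O)(OCC)OCC | starting material
30 | 4-methoxybenzyl alcohol | COc1ccc(CO)cc1 | starting material
31 | ethyl 2-(diethoxyphosphoryl)-3-[(4-methoxybenzyl)oxy]propanoate (racemic) | CCOC(=O)C(COCc1ccc(OC)cc1)P(=O)(OCC)OCC | intermediate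
32 | 2-(diethoxyphosphoryl)-3-[(4-methoxybenzyl)oxy]propanoic acid (racemic) | OC(=O)C(COCc1ccc(OC)cc1)P(=O)(OCC)OCC | intermediate
33 | C6 phosphonopropanoate ester of 28 | CC(C)(C)[Si](C)(C)O[C@H]1C[C@]2(C)[C@@H]3[C@@H](OC(C)=O)CC(=C)[C@@H]3[C@]2(OC(=O)C(COCc4ccc(OC)cc4)P(=O)(OCC)OCC)C1=O | intermediate
34 | butenolide with C13 OPMB, C8 OTBS, C2 OAc, C4=C15 | CC(C)(C)[Si](C)(C)O[C@H]1C[C@]2(C)[C@@H]3[C@@H](OC(C)=O)CC(=C)[C@@H]3[C@@]23OC(=O)C(COCc4ccc(OC)cc4)=C13 | intermediate
35 | C4α tertiary alcohol of 34 | CC(C)(C)[Si](C)(C)O[C@H]1C[C@]2(C)[C@@H]3[C@@H](OC(C)=O)C[C@@](C)(O)[C@@H]3[C@@]23OC(=O)C(COCc4ccc(OC)cc4)=C13 | intermediate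
36 | C13 primary alcohol | CC(C)(C)[Si](C)(C)O[C@H]1C[C@]2(C)[C@@H]3[C@@H](OC(C)=O)C[C@@](C)(O)[C@@H]3[C@@]23OC(=O)C(CO)=C13 | intermediate
37 | C13 acetate, C8 OTBS | CC(C)(C)[Si](C)(C)O[C@H]1C[C@]2(C)[C@@H]3[C@@H](OC(C)=O)C[C@@](C)(O)[C@@H]3[C@@]23OC(=O)C(COC(C)=O)=C13 | intermediate
38 | C8α alcohol (target lacking the tigloyl group) | O[C@H]1C[C@]2(C)[C@@H]3[C@@H](OC(C)=O)C[C@@](C)(O)[C@@H]3[C@@]23OC(=O)C(COC(C)=O)=C13 | intermediate
39 | tiglic acid | C/C=C(\C)C(=O)O | starting material
40 | tiglic 2,4,6-trichlorobenzoic anhydride | C/C=C(\C)C(=O)OC(=O)c1c(Cl)cc(Cl)cc1Cl | intermediate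
41 | CNP0210373.1 | C/C=C(\C)C(=O)O[C@H]1C[C@]2(C)[C@@H]3[C@@H](OC(C)=O)C[C@@](C)(O)[C@@H]3[C@@]23OC(=O)C(COC(C)=O)=C13 | target

## Step count and least certain steps

Total: 30 steps. Longest linear sequence: 28 steps (steps 1–21 and 24–30); steps 22–23 make acid 32.

Step 11 (key step). The 1,3-displacement has to build a highly strained episulfone at two bridgeheads; if ring closure is slow, the carbanion may only exchange or lose its chlorine by halophilic attack, and the strained olefin may add alkoxide. Fallback, from 13 to 16: sulfone 13 is deprotonated twice with n-BuLi to the bridgehead α,α′-dilithio sulfone F1, and oxidation with CuCl2 couples the two carbanion carbons by electron transfer to the same episulfone 15, which loses SO2 to 16. No displacement at a bridgehead carbon is involved.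

Step 2. Cycloaddition to a tetrasubstituted olefin may be too slow, so that the ylide is consumed by self-condensation. Fallback, from 3 to 8: the ylide from 3 is added to commercial 3-methylcyclopent-2-en-1-one, a trisubstituted enone, to give rac-cis-6a-methylhexahydro-1H-cyclopenta[c]thiophen-4-one F2; mCPBA gives the keto sulfone F3; thermodynamic silylation (Me3SiCl, NaI, Et3N, MeCN) gives the ring-fusion trimethylsilyl enol ether F4; Rubottom oxidation with mCPBA places the C6 hydroxyl cis to C14 in the racemic hydroxy keto sulfone F5; ketalization with the bis-silyl ether of (2R,3R)-butane-2,3-diol and separation of the diastereomers gives 8.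

Step 6. Regiocontrol of the second lithiation may be lost (C5 instead of C1), which after cyclization puts the bridge ketone at C2. Fallback, from 8 to 11: the C5 adduct F6 is cyclized as in step 7 to the isomeric bridged C2 ketone F7; Saegusa–Ito dehydrogenation gives the C2-keto C3=C4 enone F8; alkaline hydroperoxide epoxidation gives the epoxy ketone F9; Wharton transposition (hydrazine hydrate, AcOH) gives the C4 allylic alcohol F10; oxidation with MnO2 gives the C4-keto C2=C3 enone F11; hydrogenation (H2, Pd/C) gives 11.

Step 12. Hydrogen may be delivered partly to the β face, which would give the anti tricycle. Fallback, from 16 to 17: the MOM ether of 16 is removed (Me3SiOTf, 2,2′-bipyridyl; H2O) to the C6 cyclobutenol F12; hydroxyl-directed hydrogenation with [Ir(cod)(PCy3)(py)]PF6 delivers hydrogen syn to the α hydroxyl to give the tricyclic alcohol F13; MOMCl and i-Pr2NEt return 17.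

Step 24 (with step 21). Acylation of the very hindered tertiary cyclobutanol may be slow, and base-promoted α-ketol ring expansion of 28 (C5 migrating from C6 to C7) may then take over. Fallback, from 28 to 37: the small, reactive acryloyl chloride (i-Pr2NEt, −78 °C) gives the C6 acrylate F14; a phosphine-catalysed intramolecular Morita–Baylis–Hillman reaction onto the C7 ketone gives the α-methylene β-hydroxy lactone F15; acetylation gives the tertiary allylic acetate F16; DABCO-mediated 1,3-transposition of the acetate gives the acetoxymethyl butenolide F17, which already carries the C13 acetate; Mukaiyama hydration as in step 26 gives 37.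

## Further compounds

F1 | step 11 | bridgehead α,α′-dilithio derivative of sulfone 13 | C1C[C@]2(C)[C@@]3([Li])CCC(OC)(OC)[C@]([Li])(S3(=O)=O)[C@]2(OCOC)C14O[C@H](C)[C@@H](C)O4
F2 | step 2 | rac-cis-6a-methylhexahydro-1H-cyclopenta[c]thiophen-4-one | C1C[C@]2(C)CSC[C@@H]2C1=O
F3 | step 2 | rac-cis-6a-methylhexahydro-1H-cyclopenta[c]thiophen-4-one 2,2-dioxide | C1C[C@]2(C)CS(=O)(=O)C[C@@H]2C1=O
F4 | step 2 | ring-fusion trimethylsilyl enol ether of F3 | C1C[C@]2(C)CS(=O)(=O)CC2=C1O[Si](C)(C)C
F5 | step 2 | rac-cis-3a-hydroxy-6a-methylhexahydro-1H-cyclopenta[c]thiophen-4-one 2,2-dioxide | C1C[C@]2(C)CS(=O)(=O)C[C@]2(O)C1=O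
F6 | step 6 | sulfone 8 with the 2-(methoxycarbonyl)ethyl group on C5 | C1C[C@]2(C)CS(=O)(=O)[C@@H](CCC(=O)OC)[C@]2(O)C13O[C@H](C)[C@@H](C)O3
F7 | step 6 | bridged keto sulfone with the ketone at C2 | C1C[C@]2(C)[C@H]3C(=O)CC[C@H](S3(=O)=O)[C@]2(O)C14O[C@H](C)[C@@H](C)O4
F8 | step 6 | bridged C2-keto C3=C4 enone | C1C[C@]2(C)[C@H]3C(=O)C=C[C@H](S3(=O)=O)[C@]2(O)C14O[C@H](C)[C@@H](C)O4
F9 | step 6 | bridged C2-keto C3,C4-epoxide | C1C[C@]2(C)[C@H]3C(=O)[C@H]4O[C@H]4[C@H](S3(=O)=O)[C@]2(O)C15O[C@H](C)[C@@H](C)O5
F10 | step 6 | bridged C4 allylic alcohol with C2=C3 | C1C[C@]2(C)[C@H]3C=C[C@@H](O)[C@H](S3(=O)=O)[C@]2(O)C14O[C@H](C)[C@@H](C)O4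
F11 | step 6 | bridged C4-keto C2=C3 enone | C1C[C@]2(C)[C@H]3C=CC(=O)[C@H](S3(=O)=O)[C@]2(O)C14O[C@H](C)[C@@H](C)O4
F12 | step 12 | C6 alcohol of cyclobutene 16 | C1C[C@]2(C)C3=C([C@]2(O)C14O[C@H](C)[C@@H](C)O4)C(OC)(OC)CC3
F13 | step 12 | C6 alcohol of tricycle 17 | C1C[C@]2(C)[C@@H]3CCC(OC)(OC)[C@@H]3[C@]2(O)C14O[C@H](C)[C@@H](C)O4
F14 | step 24 | C6 acrylate of 28 | CC(C)(C)[Si](C)(C)O[C@H]1C[C@]2(C)[C@@H]3[C@@H](OC(C)=O)CC(=C)[C@@H]3[C@]2(OC(=O)C=C)C1=O
F15 | step 24 | α-methylene β-hydroxy lactone (C7 tertiary alcohol) | CC(C)(C)[Si](C)(C)O[C@H]1C[C@]2(C)[C@@H]3[C@@H](OC(C)=O)CC(=C)[C@@H]3[C@@]23OC(=O)C(=C)[C@@]13O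
F16 | step 24 | C7 tertiary allylic acetate of F15 | CC(C)(C)[Si](C)(C)O[C@H]1C[C@]2(C)[C@@H]3[C@@H](OC(C)=O)CC(=C)[C@@H]3[C@@]23OC(=O)C(=C)[C@@]13OC(C)=O
F17 | step 24 | acetoxymethyl butenolide with C4=C15 and C8 OTBS | CC(C)(C)[Si](C)(C)O[C@H]1C[C@]2(C)[C@@H]3[C@@H](OC(C)=O)CC(=C)[C@@H]3[C@@]23OC(=O)C(COC(C)=O)=C13
A1 | alternative 1 | 8-hydroxy 5-4-5 tetracycle (identical with 38) | O[C@H]1C[C@]2(C)[C@@H]3[C@@H](OC(C)=O)C[C@@](C)(O)[C@@H]3[C@@]23OC(=O)C(COC(C)=O)=C13
A2 | alternative 1 | germacra-1(10),5,7(11)-trien-12,6-olide with both ring olefins ring-cis | O[C@H]1C/C(C)=C\[C@@H](OC(C)=O)C[C@@](C)(O)/C=C2/OC(=O)C(COC(C)=O)=C12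
A3 | alternative 2 | C10-quaternary cyclobutanone with dithiane chain | CC1(SCCCS1)C[C@]2(C)[C@@H]3[C@@H](O[Si](C)(C)C(C)(C)C)C[C@@](C)(O[Si](CC)(CC)CC)[C@@H]3C2=O
A4 | alternative 2 | α-methylene cyclobutanone of rings A and B | C=C1[C@@H]2[C@@H](O[Si](C)(C)C(C)(C)C)C[C@@](C)(O[Si](CC)(CC)CC)[C@@H]2C1=O
A5 | alternative 3 | tricyclic bicyclo[3.2.0]heptadienone | O=C1C=C[C@]2(C)C3=C([C@]12OCc4ccccc4)C(=O)C[C@H]3O[Si](C)(C)C(C)(C)C
A6 | alternative 3 | ring-A-fused 2-benzyloxy-5-methyltropone | O=C1C=CC(C)=C2[C@H](O[Si](C)(C)C(C)(C)C)CC(=O)C2=C1OCc1ccccc1
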